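The constants 4.5 × 10⁻⁴ L mol⁻¹ s⁻¹ and 4.4 × 10⁻⁴ L mol⁻¹ s⁻¹ are close, so the split of the starting material between intermediate A and side product A rests on the two concentrations beside them.

    starting material + coupling partner → intermediate A (k1 = 4.5 × 10⁻⁴ L mol⁻¹ s⁻¹)
    second reagent + intermediate A → intermediate B (k2 = 1.5 × 10⁻⁴ L mol⁻¹ s⁻¹)
    third reagent + intermediate B → target (k3 = 0.013 L mol⁻¹ s⁻¹)
    starting material + second reagent → side product A (k4 = 4.4 × 10⁻⁴ L mol⁻¹ s⁻¹)
    intermediate B → side product B (k5 = 2.4 × 10⁻⁵ s⁻¹)
    gas ⇌ third reagent, rate k6*(csat - [third reagent]) (k6 = 1.4 × 10⁻⁴ s⁻¹, csat = 9.2 mM)

| flask | starting material | coupling partner | second reagent | gas | time | remark |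
|---|---|---|---|---|---|---|
| eta | 0.10 M | 0.120 M | 0.200 M | 9.2 mM (held) | 3.0 d | everything together at the start |
| delta | 0.10 M | 0.120 M (fed, over 6.0 h) | 0.200 M | 9.2 mM (held) | 3.0 d | all else is in the flask from the start; the feed brings no volume worth counting |
| gamma | 0.10 M (fed, over 2.5 d) | 0.120 M | 0.200 M | 9.2 mM (held) | 3.0 d | all else is in the flask from the start; the feed brings no volume worth counting |
| epsilon | 0.10 M | 0.120 M (fed, over 2.5 d) | 0.200 M | 9.2 mM (held) | 3.0 d | all else is in the flask from the start; the feed brings no volume worth counting |

- the best flask by amount of target, in percent of the starting material charged; "all alike" if 1.5 percentage points covers them all (eta / delta / gamma / epsilon / all alike)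
- amount of target at the end, in percent of the starting material charged, eta
- amount of target at the end, in percent of the starting material charged, delta
- amount of target at the end, in percent of the starting material charged, gamma
- amount of target at the end, in percent of the starting material charged, epsilon

- at the start none of third reagent is dissolved
- run time (eta): 3.0 d

At the charges, coupling consumes starting material at 5.40 × 10⁻⁵ s⁻¹ and the side path at 8.80 × 10⁻⁵ s⁻¹, which is faster, so 38.0% goes into coupling. I called this the branch share, the coupling rate over the sum of both rates, a selectivity read from [coupling partner] and [second reagent].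

Intermediate B then chooses between the third reagent and its own loss. I took [third reagent] near saturation, since transfer offers 1.29 × 10⁻⁶ M s⁻¹ against a mean need of 1.47 × 10⁻⁷ M s⁻¹. That lets 83.3% of intermediate B reach target.

With a fed coupling partner, the concentration that matters changes. Starting material's lifetime against the second reagent at that reagent's charge is 0.132 d, a value for the start, since [second reagent] falls as it is used, and as a rough time I used for [coupling partner] what the feed delivers in that time.

- eta, gamma: [coupling partner] 0.120 M, branch share 38.0%, target 31.7%
- delta: [coupling partner] 0.0631 M, branch share 24.4%, target 20.3%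
- epsilon: [coupling partner] 0.00631 M, branch share 3.13%, target 2.61%

Gamma shares the top row with eta, since its coupling partner stands charged in the flask. Going down, delta has about half of that concentration, and epsilon has ten times less again, so the target column falls with it.

But gamma's last starting material arrives at 2.5 d, and intermediate A lives 0.772 d at [second reagent] of 0.100 M, longer than the 0.500 d remaining. Gamma therefore drops below its row, and I put eta first.

The forecast, made apart from mine, also chose eta, with 29.5% for eta, 17% for delta, 28% for gamma and 5.3% for epsilon, and said “feeding the coupling partner starves the productive step”.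

The flasks gave 30.1% in eta, 18.2% in delta, 27.2% in gamma and 4.09% in epsilon, with eta first. Eta held 61.6% side product A at 3.00 d, beside 62.0% from one minus the branch share reckoned at the charges. In a neighbour of eta charged with 0.48 M of coupling partner, the branch share at the charges becomes 71.1%, leaving 28.9% for side product A and 59.2% for target. That flask held 28.6% side product A and 52.9% target.

The numbers of this flask are invented.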